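**Retrosynthetic overview**
- The target is unmasked by a last O6 desilylation; its only carbocycle, the 10-membered ring, is closed by ring-closing metathesis at C1=C10 (Z) of an acyclic diene ester.
- The C8 ester comes from a C8 alcohol made by copper-catalysed isopropenyl Grignard opening of a terminal C8–C9 epoxide, with O6 held as a silyl ether.
- Both epoxides come from one anti homoallylic/allylic alcohol: lipase-mediated peracid epoxidation (C4, C5), then vanadium-directed homoallylic epoxidation (C8).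
- That alcohol (C6, C7) comes from a chiral phosphoric acid-catalysed allylboration of (2E)-3-methylhepta-2,6-dienal with an (E)-γ-isopropylallyl boronate.
- Ring order: C4–C5 oxirane, then the transient C8–C9 oxirane, then the 10-membered carbocycle last.

Assumption: ring positions are given in germacrane numbering (C1=C10 alkene, C4–C5 epoxide, C6 OH, C7 isopropyl, C8 ester), and metal alkoxides or borate esters that are only hydrolysed on work-up are not listed as separate compounds.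

**Step 1**
Reactants: 1 ethyl but-2-ynoate; 2 but-3-en-1-ylmagnesium bromide
Product: 5 ethyl (2E)-3-methylhepta-2,6-dienoate, via but-3-enylcopper 3 (not isolated), via alkenylcopper adduct 4 (not isolated)
Conditions: CuBr·SMe2 (1.1 equiv), THF, −40 °C; then 1, −78 °C, 2 h; aq. NH4Cl at −78 °C
Reagents that add atoms: none
Why: Syn carbocupration (conjugate addition) of the organocopper to the ynoate, with protonation at −78 °C and retention, places the new butenyl group trans to the ester, giving the (E)-trisubstituted alkene.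

**Step 2**
Reactants: 5 ethyl (2E)-3-methylhepta-2,6-dienoate
Product: 6 (2E)-3-methylhepta-2,6-dien-1-ol
Conditions: iBu2AlH (2.3 equiv), CH2Cl2, −78 → 0 °C; aq. potassium sodium tartrate
Reagents that add atoms: none
Why: Hydride reduction of the conjugated ester gives the allylic alcohol by 1,2-reduction without touching either alkene.

**Step 3**
Reactants: 6 (2E)-3-methylhepta-2,6-dien-1-ol
Product: 7 (2E)-3-methylhepta-2,6-dienal
Conditions: MnO2 (15 equiv), CH2Cl2, rt
Reagents that add atoms: none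
Why: Allylic oxidation with MnO2 stops at the enal and does not isomerise the trisubstituted alkene.

**Step 4**
Reactants: 8 3-methylbut-1-yne
Product: 9 4,4,5,5-tetramethyl-2-[(1E)-3-methylbut-1-en-1-yl]-1,3,2-dioxaborolane
Conditions: pinacolborane (1.1 equiv), Cp2Zr(H)Cl (5 mol%), Et3N (10 mol%), CH2Cl2, rt, sealed vessel
Reagents that add atoms: pinacolborane, B1OC(C)(C)C(C)(C)O1
Why: Zirconium-catalysed syn, anti-Markovnikov hydroboration of the terminal alkyne gives only the (E)-alkenylboronate.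

**Step 5**
Reactants: 9 4,4,5,5-tetramethyl-2-[(1E)-3-methylbut-1-en-1-yl]-1,3,2-dioxaborolane
Product: 11 4,4,5,5-tetramethyl-2-[(2E)-4-methylpent-2-en-1-yl]-1,3,2-dioxaborolane, via lithium chloromethyl boronate complex 10 (not isolated)
Conditions: BrCH2Cl (1.5 equiv), n-BuLi (1.4 equiv), THF, −78 °C → rt
Reagents that add atoms: bromochloromethane, ClCBr
Why: Matteson homologation: chloromethyllithium adds to boron and the alkenyl group undergoes 1,2-migration with loss of chloride and retention of the (E) geometry, giving the γ-isopropyl allylboronate.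

**Step 6**
Reactants: 7 (2E)-3-methylhepta-2,6-dienal; 11 4,4,5,5-tetramethyl-2-[(2E)-4-methylpent-2-en-1-yl]-1,3,2-dioxaborolane
Product: 12 (3R,4R,5E)-6-methyl-3-(propan-2-yl)deca-1,5,9-trien-4-ol
Conditions: (R)-TRIP [(R)-3,3'-bis(2,4,6-triisopropylphenyl)-1,1'-binaphthyl-2,2'-diyl hydrogen phosphate] (5 mol%), 4 Å MS, toluene, −30 → 0 °C, 48 h; aq. NaHCO3
Reagents that add atoms: none
Why: Chiral phosphoric acid-catalysed allylboration through a closed chair (Zimmerman–Traxler) transition state: the (E)-boronate gives the anti relationship and the (R)-catalyst directs allyl transfer to the Re face of the aldehyde, setting C6 and C7 as the first stereocentres.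

**Step 7**
Reactants: 12 (3R,4R,5E)-6-methyl-3-(propan-2-yl)deca-1,5,9-trien-4-ol
Product: 13 (1R,2R)-1-[(2S,3S)-3-(but-3-en-1-yl)-3-methyloxiran-2-yl]-2-(propan-2-yl)but-3-en-1-ol
Conditions: lipase (immobilised Candida antarctica lipase B, Novozym 435), octanoic acid (0.3 equiv), 30% aq. H2O2 (1.3 equiv, slow addition), toluene, 25 °C
Reagents that add atoms: hydrogen peroxide, OO
Why: Lipase-mediated Prilezhaev epoxidation: the lipase perhydrolyses octanoic acid to peroctanoic acid, which attacks only the electron-rich trisubstituted alkene on the face of the C6 hydroxyl in the conformer that minimises allylic 1,3-strain with the cis methyl, giving the threo (C4 S, C5 S) epoxide.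

**Step 8**
Reactants: 13 (1R,2R)-1-[(2S,3S)-3-(but-3-en-1-yl)-3-methyloxiran-2-yl]-2-(propan-2-yl)but-3-en-1-ol
Product: 14 (1R,2S)-1-[(2S,3S)-3-(but-3-en-1-yl)-3-methyloxiran-2-yl]-3-methyl-2-[(2S)-oxiran-2-yl]butan-1-ol
Conditions: VO(acac)2 (10 mol%), t-BuOOH (2 equiv, in decane), CH2Cl2, 0 °C → rt, 24 h
Reagents that add atoms: tert-butyl hydroperoxide, CC(C)(C)OO
Why: Vanadium-catalysed hydroxyl-directed epoxidation of the homoallylic alkene through a chair-like vanadate ester with the oxiranyl, isopropyl and terminal CH2 groups all equatorial delivers oxygen 1,3-syn to O6 and sets C8, while the remote vinyl group is not reached.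

**Step 9**
Reactants: 14 (1R,2S)-1-[(2S,3S)-3-(but-3-en-1-yl)-3-methyloxiran-2-yl]-3-methyl-2-[(2S)-oxiran-2-yl]butan-1-ol
Product: 15 triethyl{[(1R,2R)-1-[(2S,3S)-3-(but-3-en-1-yl)-3-methyloxiran-2-yl]-3-methyl-2-[(2S)-oxiran-2-yl]butyl]oxy}silane
Conditions: Et3SiCl (1.5 equiv), imidazole (3 equiv), DMAP (cat.), DMF, 0 °C → rt
Reagents that add atoms: chlorotriethylsilane, CC[Si](Cl)(CC)CC
Why: Silylation of the only hydroxyl under non-acidic conditions masks O6 so that the two oxygens stay differentiated and no alkoxide can attack either epoxide in the next step.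

**Step 10**
Reactants: 15 triethyl{[(1R,2R)-1-[(2S,3S)-3-(but-3-en-1-yl)-3-methyloxiran-2-yl]-3-methyl-2-[(2S)-oxiran-2-yl]butyl]oxy}silane; 16 prop-1-en-2-ylmagnesium bromide
Product: 17 (4R,5R,6R)-6-[(2S,3S)-3-(but-3-en-1-yl)-3-methyloxiran-2-yl]-2-methyl-5-(propan-2-yl)-6-[(triethylsilyl)oxy]hex-1-en-4-ol
Conditions: 16 (3 equiv), CuBr·SMe2 (15 mol%), THF, −40 → −20 °C; aq. NH4Cl at −20 °C
Reagents that add atoms: none
Why: Copper-catalysed SN2 opening of the monosubstituted epoxide at its CH2 terminus is far faster than attack on the shielded trisubstituted epoxide, so C8 keeps its configuration, and the cold quench avoids silyl migration.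

**Step 11**
Reactants: 17 (4R,5R,6R)-6-[(2S,3S)-3-(but-3-en-1-yl)-3-methyloxiran-2-yl]-2-methyl-5-(propan-2-yl)-6-[(triethylsilyl)oxy]hex-1-en-4-ol; 18 3,4,5-trimethoxybenzoyl chloride
Product: 19 (4R,5R,6R)-6-[(2S,3S)-3-(but-3-en-1-yl)-3-methyloxiran-2-yl]-2-methyl-5-(propan-2-yl)-6-[(triethylsilyl)oxy]hex-1-en-4-yl 3,4,5-trimethoxybenzoate
Conditions: 18 (1.5 equiv), DMAP (1.5 equiv), Et3N (3 equiv), CH2Cl2, 0 °C → rt
Reagents that add atoms: none
Why: DMAP-catalysed acylation of the single free secondary alcohol installs the aryl ester at O8 with retention, since the C–O bond is not touched.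

**Step 12**
Reactants: 19 (4R,5R,6R)-6-[(2S,3S)-3-(but-3-en-1-yl)-3-methyloxiran-2-yl]-2-methyl-5-(propan-2-yl)-6-[(triethylsilyl)oxy]hex-1-en-4-yl 3,4,5-trimethoxybenzoate
Product: 20 (1S,2R,3R,4R,6Z,10S)-6,10-dimethyl-3-(propan-2-yl)-2-[(triethylsilyl)oxy]-11-oxabicyclo[8.1.0]undec-6-en-4-yl 3,4,5-trimethoxybenzoate
Conditions: second-generation Hoveyda–Grubbs catalyst, RuCl2(H2IMes)(=CH-C6H4-2-OiPr) (10 mol%), 1,4-benzoquinone (20 mol%), toluene (1 mM), 80 °C
Reagents that add atoms: none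
Why: Ring-closing metathesis of the vinyl and 1,1-disubstituted alkenes at high dilution forms C1=C10 with loss of ethylene, and in a 10-membered ring only the less strained Z (cis) trisubstituted alkene is expected; the epoxide, ester and silyl ether are inert to the catalyst.

**Step 13**
Reactants: 20 (1S,2R,3R,4R,6Z,10S)-6,10-dimethyl-3-(propan-2-yl)-2-[(triethylsilyl)oxy]-11-oxabicyclo[8.1.0]undec-6-en-4-yl 3,4,5-trimethoxybenzoate
Product: 21 (1S,2R,3S,4R,6Z,10S)-2-hydroxy-6,10-dimethyl-3-(propan-2-yl)-11-oxabicyclo[8.1.0]undec-6-en-4-yl 3,4,5-trimethoxybenzoate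
Conditions: Bu4NF, AcOH (1:1, 3 equiv), THF, 0 °C → rt
Reagents that add atoms: none
Why: Buffered fluoride desilylation frees the C6 hydroxyl without base-induced 1,3-acyl migration or Payne rearrangement and without acid-induced transannular opening of the epoxide.

**Compound list**
1 | ethyl but-2-ynoate | CCOC(=O)C#CC | starting material
2 | but-3-en-1-ylmagnesium bromide | C=CCC[Mg]Br | starting material
3 | but-3-en-1-ylcopper (not isolated) | C=CCC[Cu] | intermediate
4 | ethyl (2Z)-2-cuprio-3-methylhepta-2,6-dienoate (not isolated) | CCOC(=O)/C([Cu])=C(\C)CCC=C | intermediate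
5 | ethyl (2E)-3-methylhepta-2,6-dienoate | CCOC(=O)/C=C(\C)CCC=C | intermediate
6 | (2E)-3-methylhepta-2,6-dien-1-ol | OC/C=C(\C)CCC=C | intermediate
7 | (2E)-3-methylhepta-2,6-dienal | O=C/C=C(\C)CCC=C | intermediate
8 | 3-methylbut-1-yne | CC(C)C#C | starting material
9 | 4,4,5,5-tetramethyl-2-[(1E)-3-methylbut-1-en-1-yl]-1,3,2-dioxaborolane | CC(C)/C=C/B1OC(C)(C)C(C)(C)O1 | intermediate
10 | lithium (chloromethyl)[(1E)-3-methylbut-1-en-1-yl](pinacolato)borate (not isolated) | CC(C)/C=C/[B-]1(CCl)OC(C)(C)C(C)(C)O1.[Li+] | intermediate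
11 | 4,4,5,5-tetramethyl-2-[(2E)-4-methylpent-2-en-1-yl]-1,3,2-dioxaborolane | CC(C)/C=C/CB1OC(C)(C)C(C)(C)O1 | intermediate
12 | (3R,4R,5E)-6-methyl-3-(propan-2-yl)deca-1,5,9-trien-4-ol | C=CCC/C(C)=C/[C@H](O)[C@H](C(C)C)C=C | intermediate
13 | (1R,2R)-1-[(2S,3S)-3-(but-3-en-1-yl)-3-methyloxiran-2-yl]-2-(propan-2-yl)but-3-en-1-ol | C=CCC[C@]1(C)O[C@H]1[C@H](O)[C@H](C(C)C)C=C | intermediate
14 | (1R,2S)-1-[(2S,3S)-3-(but-3-en-1-yl)-3-methyloxiran-2-yl]-3-methyl-2-[(2S)-oxiran-2-yl]butan-1-ol | C=CCC[C@]1(C)O[C@H]1[C@H](O)[C@H](C(C)C)[C@H]2CO2 | intermediate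
15 | triethyl{[(1R,2R)-1-[(2S,3S)-3-(but-3-en-1-yl)-3-methyloxiran-2-yl]-3-methyl-2-[(2S)-oxiran-2-yl]butyl]oxy}silane | C=CCC[C@]1(C)O[C@H]1[C@H](O[Si](CC)(CC)CC)[C@H](C(C)C)[C@H]2CO2 | intermediate
16 | prop-1-en-2-ylmagnesium bromide | C=C(C)[Mg]Br | starting material
17 | (4R,5R,6R)-6-[(2S,3S)-3-(but-3-en-1-yl)-3-methyloxiran-2-yl]-2-methyl-5-(propan-2-yl)-6-[(triethylsilyl)oxy]hex-1-en-4-ol | C=CCC[C@]1(C)O[C@H]1[C@H](O[Si](CC)(CC)CC)[C@H](C(C)C)[C@H](O)CC(C)=C | intermediate
18 | 3,4,5-trimethoxybenzoyl chloride | COc1cc(C(Cl)=O)cc(OC)c1OC | starting material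
19 | (4R,5R,6R)-6-[(2S,3S)-3-(but-3-en-1-yl)-3-methyloxiran-2-yl]-2-methyl-5-(propan-2-yl)-6-[(triethylsilyl)oxy]hex-1-en-4-yl 3,4,5-trimethoxybenzoate | C=CCC[C@]1(C)O[C@H]1[C@H](O[Si](CC)(CC)CC)[C@H](C(C)C)[C@@H](CC(C)=C)OC(=O)c2cc(OC)c(OC)c(OC)c2 | intermediate
20 | (1S,2R,3R,4R,6Z,10S)-6,10-dimethyl-3-(propan-2-yl)-2-[(triethylsilyl)oxy]-11-oxabicyclo[8.1.0]undec-6-en-4-yl 3,4,5-trimethoxybenzoate | COc1cc(C(=O)O[C@@H]2C/C(C)=C\CC[C@]3(C)O[C@H]3[C@H](O[Si](CC)(CC)CC)[C@@H]2C(C)C)cc(OC)c1OC | intermediate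
21 | (1S,2R,3S,4R,6Z,10S)-2-hydroxy-6,10-dimethyl-3-(propan-2-yl)-11-oxabicyclo[8.1.0]undec-6-en-4-yl 3,4,5-trimethoxybenzoate (CNP0260213.11) | COc1cc(C(=O)O[C@@H]2C/C(C)=C\CC[C@]3(C)O[C@H]3[C@H](O)[C@@H]2C(C)C)cc(OC)c1OC | target

**Step count**
Total: 13 steps. Longest linear sequence: 11 steps (steps 1–3 and 6–13); steps 4–5 form a two-step side branch that joins at step 6.

**Three steps most likely to fail**

Step 12 (ring-closing metathesis). Initiation at the 1,1-disubstituted alkene is slow and the 10-membered ring is strained, so dimers may dominate. The fallback is a relay metathesis that sets out from 15 and comes back at 20. But-2-yn-1-ol is reduced with NaAlH2(OCH2CH2OMe)2 and iodinated to (2Z)-3-iodobut-2-en-1-ol F1, which is O-allylated (NaH, allyl bromide) to (2Z)-3-iodo-1-(prop-2-en-1-yloxy)but-2-ene F2. Iodine–magnesium exchange with i-PrMgCl·LiCl gives [(2Z)-4-(prop-2-en-1-yloxy)but-2-en-2-yl]magnesium chloride F3. With CuBr·SMe2 (cat.) this opens 15 at the terminal epoxide carbon to (2Z,5R,6R,7R)-7-[(2S,3S)-3-(but-3-en-1-yl)-3-methyloxiran-2-yl]-3-methyl-6-(propan-2-yl)-1-(prop-2-en-1-yloxy)-7-[(triethylsilyl)oxy]hept-2-en-5-ol F4. Acylation with 18 as in step 11 gives (2Z,5R,6R,7R)-7-[(2S,3S)-3-(but-3-en-1-yl)-3-methyloxiran-2-yl]-3-methyl-6-(propan-2-yl)-1-(prop-2-en-1-yloxy)-7-[(triethylsilyl)oxy]hept-2-en-5-yl 3,4,5-trimethoxybenzoate F5. The ruthenium catalyst then loads on the unhindered allyl ether, expels 2,5-dihydrofuran to place the carbene directly on C10, and this carbene closes onto the C1 vinyl group to give 20.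

Step 6 (catalytic asymmetric allylboration). The γ-isopropyl boronate and the β,β-disubstituted enal are both hindered, so rate and enantioselectivity may fall. The fallback changes the allyl metal and the catalyst; it sets out from 7 and comes back at 12. 4-Methylpent-1-en-3-ol and PBr3 give (2E)-1-bromo-4-methylpent-2-ene F6. Aldehyde 7 and F6 are joined in a catalytic asymmetric Nozaki–Hiyama–Kishi allylation (CrCl2 10 mol%, chiral bis(oxazolinyl)carbazole ligand, Mn, Me3SiCl, i-Pr2NEt, THF). The γ-substituted allylchromium adds through a chair to give the anti adduct as trimethyl{[(3R,4R,5E)-6-methyl-3-(propan-2-yl)deca-1,5,9-trien-4-yl]oxy}silane F7, and dilute HCl work-up returns 12.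

Step 8 (vanadium-directed homoallylic epoxidation). Terminal alkenes react slowly and the diastereoselectivity may be only moderate. The fallback is an iodocarbonate cyclisation that sets out from 13 and comes back at 14. Boc2O and DMAP convert 13 into tert-butyl (1R,2R)-1-[(2S,3S)-3-(but-3-en-1-yl)-3-methyloxiran-2-yl]-2-(propan-2-yl)but-3-en-1-yl carbonate F8. IBr in toluene at −85 °C cyclises the carbonate onto the homoallylic alkene through a chair with all substituents equatorial, giving (4R,5S,6S)-4-[(2S,3S)-3-(but-3-en-1-yl)-3-methyloxiran-2-yl]-6-(iodomethyl)-5-(propan-2-yl)-1,3-dioxan-2-one F9 with the 1,3-syn oxygen pattern. K2CO3 in MeOH cleaves the carbonate and the C8 alkoxide displaces iodide to give 14.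

**Further compounds**
F1 | step 12 | (2Z)-3-iodobut-2-en-1-ol | C/C(I)=C/CO
F2 | step 12 | (2Z)-3-iodo-1-(prop-2-en-1-yloxy)but-2-ene | C/C(I)=C/COCC=C
F3 | step 12 | [(2Z)-4-(prop-2-en-1-yloxy)but-2-en-2-yl]magnesium chloride | C/C([Mg]Cl)=C/COCC=C
F4 | step 12 | (2Z,5R,6R,7R)-7-[(2S,3S)-3-(but-3-en-1-yl)-3-methyloxiran-2-yl]-3-methyl-6-(propan-2-yl)-1-(prop-2-en-1-yloxy)-7-[(triethylsilyl)oxy]hept-2-en-5-ol | C=CCC[C@]1(C)O[C@H]1[C@H](O[Si](CC)(CC)CC)[C@H](C(C)C)[C@H](O)C/C(C)=C\COCC=C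
F5 | step 12 | (2Z,5R,6R,7R)-7-[(2S,3S)-3-(but-3-en-1-yl)-3-methyloxiran-2-yl]-3-methyl-6-(propan-2-yl)-1-(prop-2-en-1-yloxy)-7-[(triethylsilyl)oxy]hept-2-en-5-yl 3,4,5-trimethoxybenzoate | C=CCC[C@]1(C)O[C@H]1[C@H](O[Si](CC)(CC)CC)[C@H](C(C)C)[C@@H](C/C(C)=C\COCC=C)OC(=O)c2cc(OC)c(OC)c(OC)c2
F6 | step 6 | (2E)-1-bromo-4-methylpent-2-ene | CC(C)/C=C/CBr
F7 | step 6 | trimethyl{[(3R,4R,5E)-6-methyl-3-(propan-2-yl)deca-1,5,9-trien-4-yl]oxy}silane | C=CCC/C(C)=C/[C@H](O[Si](C)(C)C)[C@H](C(C)C)C=C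
F8 | step 8 | tert-butyl (1R,2R)-1-[(2S,3S)-3-(but-3-en-1-yl)-3-methyloxiran-2-yl]-2-(propan-2-yl)but-3-en-1-yl carbonate | C=CCC[C@]1(C)O[C@H]1[C@H](OC(=O)OC(C)(C)C)[C@H](C(C)C)C=C
F9 | step 8 | (4R,5S,6S)-4-[(2S,3S)-3-(but-3-en-1-yl)-3-methyloxiran-2-yl]-6-(iodomethyl)-5-(propan-2-yl)-1,3-dioxan-2-one | C=CCC[C@]1(C)O[C@H]1[C@@H]2OC(=O)O[C@H](CI)[C@H]2C(C)C
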